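Ring C is disconnected at O1–C2 and C3–C4. When ring A is written in its ortho-quinone methide form, the atoms O1=C8a–C4a=C4 make up a heterodiene. The missing C2=C3 unit is an (E)-β-acetoxystyrene carrying ring B. One chiral-acid-catalysed inverse-demand (4+2) addition closes ring C, forms both bonds, sets C2 and C3 trans and brings C4 in already oxygenated. Only hydrolysis, alcohol oxidation and deprotection remain. The diene precursor is a hexasubstituted salicylaldehyde dimethyl acetal bearing the C6 prenyl and C8 lavandulyl chains, with the future O1 as its only free phenol. A para-Claisen–Cope shift singles out that oxygen.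

Key step: step 12

Remark (catalyst sense): the facial sense of the phosphoric acid cannot be predicted for this untested reactant pair, so it is to be established on the first run, and the enantiomer with which the (2R,3S) series prevails is used.
Remark (descriptors): the lavandulyl centre keeps the spatial arrangement of (R)-lavandulol throughout. It reads R while its CH2 carries O, I or Zn and S once it carries the arene. The target is (2R,3R), and the same arrangement at C3 reads S while C4 is sp3. Both changes are CIP priority effects only.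
Remark (C4): either C4 epimer of the cycloadduct and of the derived alcohol is serviceable, and the 3,4-trans epimer is drawn.
Remark (ring A design): with three identical protecting groups on a phloroglucinol core, the oxygens that become O1 and O5 would both sit ortho to the formyl carbon next to an alkyl chain and could not be told apart. O1 is therefore defined by its hydrogen bond to the formyl group and by the para relationship created in the Claisen–Cope shift. The lavandulyl chain is joined by palladium catalysis because an aryllithium would rather attack the allylic β-hydrogen of the iodide or the doubly activated ArCH2CH=C protons.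
Remark (dienophile design): the enol acetate is made by a geometry-retaining coupling, because enol acetylation of the arylacetaldehyde would give both alkene isomers.

Step 1
Reactants: 1 2,4,6-trihydroxybenzaldehyde
Product: 2 2-hydroxy-4,6-bis(methoxymethoxy)benzaldehyde
Conditions: MOMCl (2.2 equiv), K2CO3, acetone, 0 °C to rt
Reagents that add atoms: chloromethyl methyl ether (MOMCl), COCCl
Why: Williamson-type alkylation in which the 4-OH and one of the two equivalent ortho hydroxyls react while the last ortho hydroxyl stays locked in a hydrogen bond to the formyl oxygen, a selectivity well established for 2,4,6-trihydroxyaryl carbonyl compounds.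

Step 2
Reactants: 2 2-hydroxy-4,6-bis(methoxymethoxy)benzaldehyde; 3 prenyl bromide (1-bromo-3-methylbut-2-ene)
Product: 4 2,4-bis(methoxymethoxy)-6-[(3-methylbut-2-en-1-yl)oxy]benzaldehyde
Conditions: K2CO3, DMF, rt to 40 °C
Reagents that add atoms: none
Why: Williamson ether synthesis, since in a dipolar aprotic solvent the carbonate breaks the hydrogen bond and the phenoxide displaces the primary allylic bromide at oxygen (SN2).

Step 3
Reactants: 4 2,4-bis(methoxymethoxy)-6-[(3-methylbut-2-en-1-yl)oxy]benzaldehyde
Product: 7 6-hydroxy-2,4-bis(methoxymethoxy)-3-(3-methylbut-2-en-1-yl)benzaldehyde, via ortho-dienone 5 (not isolated), via para-dienone 6 (not isolated)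
Conditions: N,N-diethylaniline, 190–200 °C, sealed vessel, argon
Reagents that add atoms: none
Why: Tandem aromatic Claisen–Cope rearrangement in which the first [3,3] shift puts a reverse-prenyl group on the free ortho carbon, the crowded dienone 5 relays it by a second [3,3] shift to the para carbon between the two MOM ethers, and enolisation of 6 releases a phenol that is necessarily para to the prenyl group, which is the O1/C6 relationship of the target.

Step 4
Reactants: 7 6-hydroxy-2,4-bis(methoxymethoxy)-3-(3-methylbut-2-en-1-yl)benzaldehyde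
Product: 8 2-hydroxy-3-iodo-4,6-bis(methoxymethoxy)-5-(3-methylbut-2-en-1-yl)benzaldehyde
Conditions: I2 (1.05 equiv), NaHCO3, THF–H2O, 0 °C, dark
Reagents that add atoms: iodine, II
Why: Electrophilic aromatic iodination of the phenolate at the only unsubstituted ring carbon, which should be far faster than attack on the trisubstituted alkene, whose iodonium formation is reversible and finds no free hydroxyl next to it.

Step 5
Reactants: 9 (R)-lavandulol [(2R)-5-methyl-2-(prop-1-en-2-yl)hex-4-en-1-ol]
Product: 10 (R)-lavandulyl iodide [(3R)-3-(iodomethyl)-2,6-dimethylhepta-1,5-diene]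
Conditions: I2, PPh3, imidazole, CH2Cl2, 0 °C
Reagents that add atoms: iodine, II
Why: Appel reaction, in which iodide displaces the alkoxyphosphonium group at the primary carbon (SN2), so the adjacent stereocentre and both alkenes are untouched.

Step 6
Reactants: 8 2-hydroxy-3-iodo-4,6-bis(methoxymethoxy)-5-(3-methylbut-2-en-1-yl)benzaldehyde; 10 (R)-lavandulyl iodide
Product: 12 2-hydroxy-4,6-bis(methoxymethoxy)-5-(3-methylbut-2-en-1-yl)-3-[(2S)-5-methyl-2-(prop-1-en-2-yl)hex-4-en-1-yl]benzaldehyde, via lavandulylzinc iodide 11 (not isolated)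
Conditions: 10, Zn dust, LiCl, THF, 30 °C; then slow addition of 11 (1.5 equiv) to 8, Pd(OAc)2 (3 mol %), SPhos (6 mol %), THF, 25 °C
Reagents that add atoms: none
Why: Negishi sp3–sp2 coupling, in which zinc insertion and transmetalation involve only the CH2 carbon so the neighbouring stereocentre is retained, the bulky biaryl phosphine favours reductive elimination over β-hydride elimination at the di-ortho-substituted aryl palladium centre, and an alkylzinc halide neither adds to the aldehyde nor is protonated by the hydrogen-bonded phenol at a competitive rate.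

Step 7
Reactants: 12 2-hydroxy-4,6-bis(methoxymethoxy)-5-(3-methylbut-2-en-1-yl)-3-[(2S)-5-methyl-2-(prop-1-en-2-yl)hex-4-en-1-yl]benzaldehyde
Product: 13 ring A acetal 2-(dimethoxymethyl)-3,5-bis(methoxymethoxy)-4-(3-methylbut-2-en-1-yl)-6-[(2S)-5-methyl-2-(prop-1-en-2-yl)hex-4-en-1-yl]phenol
Conditions: HC(OMe)3 (5 equiv), MeOH, PPTS (5 mol %), rt; Et3N quench, filtration through Et3N-deactivated silica
Reagents that add atoms: trimethyl orthoformate, COC(OC)OC
Why: Acid-catalysed acetalisation driven by the orthoester as water scavenger, with an acid weak enough to leave aryl MOM ethers and alkenes alone and a base quench that keeps the easily ionised product intact.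

Step 8
Reactants: 14 2,4-dihydroxybenzaldehyde
Product: 15 2,4-bis(methoxymethoxy)benzaldehyde
Conditions: NaH (2.4 equiv), MOMCl (2.4 equiv), DMF, 0 °C to rt
Reagents that add atoms: chloromethyl methyl ether (MOMCl), COCCl
Why: Williamson-type alkylation of the bis-phenoxide, where full deprotonation by NaH overrides the hydrogen bond of the 2-OH so that both oxygens are protected.

Step 9
Reactants: 15 2,4-bis(methoxymethoxy)benzaldehyde
Product: 16 2-{(E)-2-[2,4-bis(methoxymethoxy)phenyl]ethenyl}-4,4,5,5-tetramethyl-1,3,2-dioxaborolane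
Conditions: CH2(Bpin)2, lithium 2,2,6,6-tetramethylpiperidide (LiTMP), THF, 0 °C; then 15, −78 °C to rt
Reagents that add atoms: bis(4,4,5,5-tetramethyl-1,3,2-dioxaborolan-2-yl)methane, CC1(C)OB(CB2OC(C)(C)C(C)(C)O2)OC1(C)C
Why: Boron–Wittig olefination, in which the α-boryl carbanion adds to the aldehyde and syn B–O elimination from the less crowded adduct should give the (E)-alkenyl boronate in a single step.

Step 10
Reactants: 16 2-{(E)-2-[2,4-bis(methoxymethoxy)phenyl]ethenyl}-4,4,5,5-tetramethyl-1,3,2-dioxaborolane
Product: 17 potassium {(E)-2-[2,4-bis(methoxymethoxy)phenyl]ethenyl}trifluoroborate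
Conditions: KHF2 (aq.), MeOH, rt
Reagents that add atoms: potassium hydrogen difluoride, [K+].[F-].F
Why: Standard fluoride exchange of a pinacol boronate to the crystalline trifluoroborate, which touches neither the alkene geometry nor the MOM ethers.

Step 11
Reactants: 17 potassium {(E)-2-[2,4-bis(methoxymethoxy)phenyl]ethenyl}trifluoroborate
Product: 18 (E)-2-[2,4-bis(methoxymethoxy)phenyl]ethenyl acetate
Conditions: AcOH (2 equiv), CuBr (10 mol %), DMAP (20 mol %), 4 Å molecular sieves, O2 (1 atm), MeCN, 60 °C
Reagents that add atoms: acetic acid, CC(=O)O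
Why: Chan–Lam-type oxidative C–O coupling of an alkenyl trifluoroborate with a carboxylic acid, in which transmetalation to copper and C–O reductive elimination both proceed with retention so that the (E) geometry is carried into the enol ester.

Step 12
Reactants: 13 ring A acetal 2-(dimethoxymethyl)-3,5-bis(methoxymethoxy)-4-(3-methylbut-2-en-1-yl)-6-[(2S)-5-methyl-2-(prop-1-en-2-yl)hex-4-en-1-yl]phenol; 18 (E)-2-[2,4-bis(methoxymethoxy)phenyl]ethenyl acetate
Product: 20 (2R,3S,4R)-2-[2,4-bis(methoxymethoxy)phenyl]-4-methoxy-5,7-bis(methoxymethoxy)-6-(3-methylbut-2-en-1-yl)-8-[(2S)-5-methyl-2-(prop-1-en-2-yl)hex-4-en-1-yl]-3,4-dihydro-2H-chromen-3-yl acetate, via methoxy ortho-quinone methide 19 (not isolated)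
Conditions: enantiopure 3,3'-bis(2,4,6-triisopropylphenyl)-1,1'-binaphthalene-2,2'-diyl hydrogen phosphate [TRIP, 10 mol %, hand chosen so that 20 is formed], 18 (1.5 equiv), 5 Å molecular sieves, toluene, −30 °C
Reagents that add atoms: none
Why: Proposed new method: the phosphoric acid ionises the very electron-rich acetal, methanol is lost, and the 4-methoxy ortho-quinone methide 19 (or its O-protonated form, tied to the chiral phosphate through the O1–H···O=P hydrogen bond) is attacked at C4 by the acetoxy-bearing alkene carbon of 18, after which O1 captures the developing C2 benzylic cation in an asynchronous inverse-demand hetero-Diels–Alder addition. The closest known reaction types are the acid-promoted (4+2) additions of quinone methides from salicylaldehyde acetals to styrenes and the chiral phosphoric acid catalysed cycloadditions of ortho-quinone methides from ortho-hydroxybenzyl alcohols, but an alkoxy-substituted methide, an enol ester dienophile and asymmetric catalysis have not been combined. Ring C closes as a six-membered ring by intermolecular (4+2) annulation, and if the addition is stepwise the last event is a 6-exo-trig attack of O1 on the para-quinone-methide-like C2 cation. C3 is set by the face of the enol ester that the 3,3'-aryl pocket of the catalyst exposes to C4 (catalyst control, as the lavandulyl centre is too remote), C2 follows from C3 by suprafacial addition to the (E)-alkene and is backed by the equatorial preference of the aryl group in a stepwise closure, and C4 depends on endo or exo approach and does not matter because step 14 makes it planar. The regiochemistry requires the benzylic carbon to carry the positive charge, which the 2,4-dioxygenated ring B secures against the weakly donating acyloxy group, and the orientation of ring A is unambiguous because O1 is the only free phenol next to the acetal. Molecular sieves take up methanol so that neither reversal nor methanolysis of the enol ester competes.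

Step 13
Reactants: 20 (2R,3S,4R)-4-methoxyflavan-3-yl acetate of step 12
Product: 21 (2R,3S,4R)-2-[2,4-bis(methoxymethoxy)phenyl]-4-hydroxy-5,7-bis(methoxymethoxy)-6-(3-methylbut-2-en-1-yl)-8-[(2S)-5-methyl-2-(prop-1-en-2-yl)hex-4-en-1-yl]-3,4-dihydro-2H-chromen-3-yl acetate
Conditions: TsOH·H2O (5 mol %), THF–H2O (4:1), 0 °C, NaHCO3 quench at full conversion
Reagents that add atoms: water, O
Why: SN1 solvolysis of a benzylic ether whose cation is stabilised by O1 and by the C5 and C7 oxygens, so that exchange with water should occur at an acidity far below that needed to cleave aryl MOM ethers, while C2 and C3 are not involved and the configuration at C4 is irrelevant.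

Step 14
Reactants: 21 (2R,3S,4R)-4-hydroxyflavan-3-yl acetate of step 13
Product: 22 (2R,3R)-2-[2,4-bis(methoxymethoxy)phenyl]-5,7-bis(methoxymethoxy)-6-(3-methylbut-2-en-1-yl)-8-[(2S)-5-methyl-2-(prop-1-en-2-yl)hex-4-en-1-yl]-4-oxo-3,4-dihydro-2H-chromen-3-yl acetate
Conditions: Dess–Martin periodinane (1.3 equiv), NaHCO3, CH2Cl2, 0 °C to rt
Reagents that add atoms: none
Why: Dess–Martin oxidation of a secondary benzylic alcohol under buffered conditions, which tolerates the isolated alkenes, the MOM ethers and the acetate and erases the C4 stereocentre without enolising C3.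

Step 15
Reactants: 22 (2R,3R)-3-acetoxyflavanone tetrakis-MOM ether of step 14
Product: 23 target CNP0207904.2 [(2R,3R)-2-(2,4-dihydroxyphenyl)-3,5,7-trihydroxy-6-(3-methylbut-2-en-1-yl)-8-[(2S)-5-methyl-2-(prop-1-en-2-yl)hex-4-en-1-yl]-2,3-dihydro-4H-chromen-4-one]
Conditions: HCl (about 1.5 M, from conc. aq. HCl) in MeOH, rt to 40 °C, monitored and neutralised at completion
Reagents that add atoms: none
Why: Acid-catalysed transacetalisation of the four aryl MOM ethers and transesterification of the activated α-keto acetate in one pot, the usual way of unmasking prenylated flavonoids, with acid chosen because dihydroflavonols epimerise and ring-contract in base and with the 2,3-trans isomer being the thermodynamic one so that C2 and C3 are retained.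

Compound list
1 | 2,4,6-trihydroxybenzaldehyde | O=Cc1c(O)cc(O)cc1O | starting material
2 | 2-hydroxy-4,6-bis(methoxymethoxy)benzaldehyde | O=Cc1c(O)cc(OCOC)cc1OCOC | intermediate
3 | prenyl bromide | CC(C)=CCBr | starting material
4 | 2,4-bis(methoxymethoxy)-6-[(3-methylbut-2-en-1-yl)oxy]benzaldehyde | O=Cc1c(OCC=C(C)C)cc(OCOC)cc1OCOC | intermediate
5 | ortho-dienone, 2,4-bis(methoxymethoxy)-5-(2-methylbut-3-en-2-yl)-6-oxocyclohexa-1,3-diene-1-carbaldehyde (racemic, transient) | O=CC1=C(OCOC)C=C(OCOC)C(C(C)(C)C=C)C1=O | intermediate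
6 | para-dienone, 2,4-bis(methoxymethoxy)-3-(3-methylbut-2-en-1-yl)-6-oxocyclohexa-1,4-diene-1-carbaldehyde (racemic, transient) | O=CC1=C(OCOC)C(CC=C(C)C)C(OCOC)=CC1=O | intermediate
7 | 6-hydroxy-2,4-bis(methoxymethoxy)-3-(3-methylbut-2-en-1-yl)benzaldehyde | O=Cc1c(O)cc(OCOC)c(CC=C(C)C)c1OCOC | intermediate
8 | 2-hydroxy-3-iodo-4,6-bis(methoxymethoxy)-5-(3-methylbut-2-en-1-yl)benzaldehyde | O=Cc1c(O)c(I)c(OCOC)c(CC=C(C)C)c1OCOC | intermediate
9 | (R)-lavandulol | C=C(C)[C@@H](CC=C(C)C)CO | starting material
10 | (R)-lavandulyl iodide, (3R)-3-(iodomethyl)-2,6-dimethylhepta-1,5-diene | C=C(C)[C@@H](CC=C(C)C)CI | intermediate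
11 | [(2R)-5-methyl-2-(prop-1-en-2-yl)hex-4-en-1-yl]zinc iodide | C=C(C)[C@@H](CC=C(C)C)C[Zn]I | intermediate
12 | 2-hydroxy-4,6-bis(methoxymethoxy)-5-prenyl-3-[(2S)-lavandulyl]benzaldehyde | C=C(C)[C@@H](CC=C(C)C)Cc1c(OCOC)c(CC=C(C)C)c(OCOC)c(C=O)c1O | intermediate
13 | ring A salicylaldehyde dimethyl acetal, 2-(dimethoxymethyl)-3,5-bis(methoxymethoxy)-4-prenyl-6-[(2S)-lavandulyl]phenol | C=C(C)[C@@H](CC=C(C)C)Cc1c(OCOC)c(CC=C(C)C)c(OCOC)c(C(OC)OC)c1O | intermediate
14 | 2,4-dihydroxybenzaldehyde | O=Cc1ccc(O)cc1O | starting material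
15 | 2,4-bis(methoxymethoxy)benzaldehyde | O=Cc1ccc(OCOC)cc1OCOC | intermediate
16 | (E)-2-[2,4-bis(methoxymethoxy)phenyl]ethenylboronic acid pinacol ester | CC1(C)OB(/C=C/c2ccc(OCOC)cc2OCOC)OC1(C)C | intermediate
17 | potassium {(E)-2-[2,4-bis(methoxymethoxy)phenyl]ethenyl}trifluoroborate | [K+].F[B-](F)(F)/C=C/c1ccc(OCOC)cc1OCOC | intermediate
18 | (E)-2-[2,4-bis(methoxymethoxy)phenyl]ethenyl acetate | CC(=O)O/C=C/c1ccc(OCOC)cc1OCOC | intermediate
19 | methoxy ortho-quinone methide, 6-(methoxymethylidene)-3,5-bis(methoxymethoxy)-4-prenyl-2-[(2S)-lavandulyl]cyclohexa-2,4-dien-1-one (exocyclic geometry not defined) | C=C(C)[C@@H](CC=C(C)C)CC1=C(OCOC)C(CC=C(C)C)=C(OCOC)C(=COC)C1=O | intermediate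
20 | (2R,3S,4R)-4-methoxy-3-acetoxyflavan, 2,3-trans, 3,4-trans epimer drawn, four MOM ethers, 6-prenyl, 8-[(2S)-lavandulyl] | C=C(C)[C@@H](CC=C(C)C)Cc1c(OCOC)c(CC=C(C)C)c(OCOC)c2c1O[C@H](c1ccc(OCOC)cc1OCOC)[C@@H](OC(C)=O)[C@@H]2OC | intermediate
21 | (2R,3S,4R)-4-hydroxy-3-acetoxyflavan, same substituents | C=C(C)[C@@H](CC=C(C)C)Cc1c(OCOC)c(CC=C(C)C)c(OCOC)c2c1O[C@H](c1ccc(OCOC)cc1OCOC)[C@@H](OC(C)=O)[C@@H]2O | intermediate
22 | (2R,3R)-3-acetoxyflavanone, same substituents | C=C(C)[C@@H](CC=C(C)C)Cc1c(OCOC)c(CC=C(C)C)c(OCOC)c2c1O[C@H](c1ccc(OCOC)cc1OCOC)[C@@H](OC(C)=O)C2=O | intermediate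
23 | CNP0207904.2, (2R,3R)-2-(2,4-dihydroxyphenyl)-3,5,7-trihydroxy-6-prenyl-8-[(2S)-lavandulyl]chroman-4-one | C=C(C)[C@@H](CC=C(C)C)Cc1c(O)c(CC=C(C)C)c(O)c2c1O[C@H](c1ccc(O)cc1O)[C@@H](O)C2=O | target

Total step count: 15.
Longest linear sequence: 10 steps (steps 1, 2, 3, 4, 6, 7, 12, 13, 14, 15, from 1 to 23).

Steps most likely to fail

1. Step 12.
- What may go wrong: weak facial discrimination by the phosphate, which would show up as a diastereomer mixture because the lavandulyl centre is fixed. Other failure modes are acyl transfer from the enol ester to the free phenol, acid-induced oligomerisation of the electron-rich styrene, and addition in the opposite orientation.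
- The fallback uses known chemistry, sets out from 12 and comes back at 23.
- 12 is alkylated with allyl bromide and K2CO3 in DMF to the O-allyl aldehyde F1.
- MeMgBr converts this into the benzylic alcohol F2, and Dess–Martin oxidation gives the acetophenone F3.
- Claisen–Schmidt condensation with 15 (KOH, EtOH) gives the (E)-chalcone F4.
- Juliá–Colonna epoxidation (poly-L-leucine, urea–H2O2, DBU, THF) is a nucleophilic epoxidation that touches only the enone. It should give the (αR,βS)-epoxychalcone F5.
- Deallylation with Pd(PPh3)4 and PhSiH3 frees O1 alone. O1 opens the epoxide at the benzylic carbon with inversion (a trace of acid if needed) to the protected trans-dihydroflavonol F6.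
- The conditions of step 15 convert F6 into 23.

2. Step 13.
- What may go wrong: participation of the C3 acetate in the C4 cation, followed by acyl shift to the C4 oxygen and eventual loss of the ester. The two hydroxyls would then no longer be differentiated before the oxidation.
- The fallback replaces the participating ester before C4 is ionised. It sets out from 20 and comes back at 23.
- Methanolysis (K2CO3, MeOH) is harmless at this stage because no carbonyl group is present, and it gives the 4-methoxyflavan-3-ol F7.
- TBSCl and imidazole in DMF give the 3-O-TBS ether F8.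
- The aqueous acid of step 13 gives the 4-hydroxy-3-silyloxyflavan F9, and Dess–Martin oxidation gives the 3-silyloxyflavanone F10.
- The conditions of step 15 remove the silyl and MOM groups together to give 23.

3. Step 6.
- What may go wrong: sluggish transmetalation and reductive elimination at the di-ortho-substituted aryl palladium centre. β-Hydride elimination and protonolysis of the organozinc by the phenol would then take over.
- The fallback changes the organometallic partner to a proton-tolerant boron reagent. It sets out from 10 and 8 and comes back at 12.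
- Copper-catalysed borylation of 10 (B2pin2, CuI, PPh3, LiOMe, DMF, rt) gives the lavandulyl pinacol boronate F11.
- KHF2 in aqueous MeOH gives the potassium lavandulyltrifluoroborate F12.
- Suzuki–Miyaura coupling of F12 with 8 (Pd(OAc)2, RuPhos, K2CO3, toluene–H2O, 80 °C) tolerates both the phenol and the aldehyde and gives 12.

Further compounds
F1 | step 12 | O-allyl aldehyde, 2-(allyloxy)-4,6-bis(methoxymethoxy)-5-prenyl-3-[(2S)-lavandulyl]benzaldehyde | C=C(C)[C@@H](CC=C(C)C)Cc1c(OCOC)c(CC=C(C)C)c(OCOC)c(C=O)c1OCC=C
F2 | step 12 | benzylic alcohol, 1-aryl-ethanol from F1 (carbinol centre unassigned) | C=C(C)[C@@H](CC=C(C)C)Cc1c(OCOC)c(CC=C(C)C)c(OCOC)c(C(C)O)c1OCC=C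
F3 | step 12 | acetophenone, 2-(allyloxy)-4,6-bis(methoxymethoxy)-5-prenyl-3-[(2S)-lavandulyl]acetophenone | C=C(C)[C@@H](CC=C(C)C)Cc1c(OCOC)c(CC=C(C)C)c(OCOC)c(C(C)=O)c1OCC=C
F4 | step 12 | (E)-chalcone from F3 and 15 | C=C(C)[C@@H](CC=C(C)C)Cc1c(OCOC)c(CC=C(C)C)c(OCOC)c(C(=O)/C=C/c2ccc(OCOC)cc2OCOC)c1OCC=C
F5 | step 12 | (αR,βS)-epoxychalcone | C=C(C)[C@@H](CC=C(C)C)Cc1c(OCOC)c(CC=C(C)C)c(OCOC)c(C(=O)[C@@H]2O[C@H]2c2ccc(OCOC)cc2OCOC)c1OCC=C
F6 | step 12 | protected trans-dihydroflavonol, (2R,3R)-3-hydroxyflavanone tetrakis-MOM ether | C=C(C)[C@@H](CC=C(C)C)Cc1c(OCOC)c(CC=C(C)C)c(OCOC)c2c1O[C@H](c1ccc(OCOC)cc1OCOC)[C@@H](O)C2=O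
F7 | step 13 | 4-methoxyflavan-3-ol (2R,3S,4R) | C=C(C)[C@@H](CC=C(C)C)Cc1c(OCOC)c(CC=C(C)C)c(OCOC)c2c1O[C@H](c1ccc(OCOC)cc1OCOC)[C@@H](O)[C@@H]2OC
F8 | step 13 | 3-O-TBS ether of F7 | C=C(C)[C@@H](CC=C(C)C)Cc1c(OCOC)c(CC=C(C)C)c(OCOC)c2c1O[C@H](c1ccc(OCOC)cc1OCOC)[C@@H](O[Si](C)(C)C(C)(C)C)[C@@H]2OC
F9 | step 13 | 4-hydroxy-3-silyloxyflavan | C=C(C)[C@@H](CC=C(C)C)Cc1c(OCOC)c(CC=C(C)C)c(OCOC)c2c1O[C@H](c1ccc(OCOC)cc1OCOC)[C@@H](O[Si](C)(C)C(C)(C)C)[C@@H]2O
F10 | step 13 | 3-silyloxyflavanone (2R,3R) | C=C(C)[C@@H](CC=C(C)C)Cc1c(OCOC)c(CC=C(C)C)c(OCOC)c2c1O[C@H](c1ccc(OCOC)cc1OCOC)[C@@H](O[Si](C)(C)C(C)(C)C)C2=O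
F11 | step 6 | lavandulyl pinacol boronate (R) | C=C(C)[C@@H](CC=C(C)C)CB1OC(C)(C)C(C)(C)O1
F12 | step 6 | potassium lavandulyltrifluoroborate (R) | [K+].C=C(C)[C@@H](CC=C(C)C)C[B-](F)(F)F
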